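I choose to judge this flask by one number, its reach 1.00: the smaller of one and the equivalents of reagent, which is the share of the charged substrate that the reagent can take up if one reagent serves one substrate.

| flask | substrate | reagent | remark | time |
|---|---|---|---|---|
| zeta | 0.25 M | 1.2 equiv | run made earlier |  |
| delta | 1 M | 1.2 equiv | run made earlier |  |
| flask | 0.50 M | 1.20 equiv |  | 8.0 h |

| run | time / h | target / % | substrate / % |
|---|---|---|---|
| zeta | 0.200 | 19 | 5 |
| zeta | 0.417 | 24 | 5 |
| zeta | 1.00 | 29 | 1 |
| zeta | 2.00 | 18 | 1 |
| zeta | 5.00 | 4 | 1 |
| zeta | 10.0 | 1 | 0 |
| delta | 0.200 | 15 | 4 |
| delta | 0.417 | 26 | 1 |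
| delta | 1.00 | 34 | 1 |
| delta | 2.00 | 20 | 0 |
| delta | 5.00 | 2 | 1 |
| delta | 10.0 | 2 | 0 |

(scatter of a reading: 2 percentage points)



* the moment within 8.0 h at which there is most target
* the amount of target, in percent of the substrate charged, at that time
* the first time at which target reaches 23%, in the same percent

The zeta and delta runs have the same reach as this flask, so they cannot test it. They can test whether [substrate] has to enter the number as well. Averaged over their shared times, the target readings of the delta run stand 0.67 percentage points above those of the zeta run, less than the scatter of one reading, 2 points, although [substrate] goes from 0.25 M to 1 M at the same equivalents of reagent, so that [reagent] rises with it. So I replace the two curves by their mean and give it to this flask at 0.50 M. I read the top at 1.00 h, where the runs show 29% and 34%, mean 31.5%. That reading times the reach gives 31.5% for this flask, with the scatter of the readings on it.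

The forecast gives 32% at 0.8 h, and 23% reached at 0.35 h, on the ground “so concentration has little effect”. It puts the peak earlier than my reading time and higher than my figure.

The flask gives 33.1% at 0.851 h, and reaches 23% at 0.323 h.

    substrate + reagent → intermediate A (k = 2.40 /M/min)
    substrate → decomposition product (k = 2.60 × 10⁻⁵ /min)
    intermediate A ⇌ intermediate B (K = 0.810, k = 0.540 /min)
    intermediate A → target (k = 0.0330 /min)
    target → over-reaction product (k = 0.0220 /min)

The forecast holds within its margins. What parts from its 32% is a smaller reagent charge: the neighbour flask at 0.480 equiv, otherwise like this one, has reach 0.480, so the same reckoning gives 15.1%; that neighbour flask gives 15.9%. In the neighbour flask reagent is the limiting reagent, with 0% of its charge left at 8.00 h, and 51% of the charged substrate is still there.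

The data come from a simulation for substances that don't exist, and the scatter is random.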